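**Assumption:** the SMILES is read as the (2S)-flavanone with an (E)-geranyl group at C6; compounds 10–12 are racemic at the ethoxyethyl acetal carbon, and 16 and 18 are racemates.

## Retrosynthetic overview

1. Target 20 ⇐ tris-MOM (2S)-flavanone 19 by acetal cleavage; 19 ⇐ racemic flavanone 18 by kinetic resolution (asymmetric transfer hydrogenation).
2. Ring C (the only ring formed) ⇐ 2'-hydroxychalcone 17 by intramolecular oxa-Michael addition.
3. Chalcone 17 ⇐ Claisen–Schmidt aldol of ring A methyl ketone 13 with ring B aldehyde 15; this forms the C2–C3 bond and joins the two fragments.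
4. Ketone 13 ⇐ two directed ortho-metalations on a differentiated phloroglucinol: geranyl between the two OMOM groups, acetyl next to the third oxygen (TIPS, later ethoxyethyl), which fixes 6- rather than 8-geranyl.
5. Silyl ether 5 ⇐ resorcinol (bis-MOM ether, C–H borylation, oxidation, silylation); 15 ⇐ syringaldehyde.

## Route

**Step 1**
Reactants: 1 resorcinol
Product: 2 1,3-bis(methoxymethoxy)benzene
Conditions: NaH, MOMCl, DMF, 0 °C to rt
Reagents that add atoms: chloromethyl methyl ether (MOMCl), COCCl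
Why: Williamson-type O-alkylation of both phenoxides gives the bis-acetal, whose OMOM groups serve later as ortho-directing groups.

**Step 2**
Reactants: 2 1,3-bis(methoxymethoxy)benzene
Product: 3 2-[3,5-bis(methoxymethoxy)phenyl]-4,4,5,5-tetramethyl-1,3,2-dioxaborolane
Conditions: B2pin2 (1.0 equiv), [Ir(OMe)(cod)]2 (1.5 mol%), 4,4'-di-tert-butyl-2,2'-bipyridine (3 mol%), THF, 80 °C
Reagents that add atoms: bis(pinacolato)diboron, CC1(C)OB(OC1(C)C)B1OC(C)(C)C(C)(C)O1
Why: Iridium-catalysed aromatic C–H borylation is sterically controlled, so a 1,3-disubstituted arene reacts only at C5, the one position not ortho to a substituent.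

**Step 3**
Reactants: 3 2-[3,5-bis(methoxymethoxy)phenyl]-4,4,5,5-tetramethyl-1,3,2-dioxaborolane
Product: 4 3,5-bis(methoxymethoxy)phenol
Conditions: 30% H2O2, 2 M NaOH, THF, 0 °C to rt; then aq. NH4Cl
Reagents that add atoms: hydrogen peroxide, OO
Why: Basic peroxide oxidation of the aryl boronate (1,2-aryl shift from boron to oxygen) gives the phenol under conditions that leave the MOM acetals untouched.

**Step 4**
Reactants: 4 3,5-bis(methoxymethoxy)phenol
Product: 5 [3,5-bis(methoxymethoxy)phenoxy]tri(propan-2-yl)silane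
Conditions: TIPSCl, imidazole, DMF, rt
Reagents that add atoms: chlorotri(propan-2-yl)silane (TIPSCl), CC(C)[Si](Cl)(C(C)C)C(C)C
Why: Silylation gives a bulky, non-coordinating ether that blocks its two neighbouring ring positions in the next metalation.

**Step 5**
Reactants: 5 [3,5-bis(methoxymethoxy)phenoxy]tri(propan-2-yl)silane; 6 geranyl bromide
Product: 8 {4-[(2E)-3,7-dimethylocta-2,6-dien-1-yl]-3,5-bis(methoxymethoxy)phenoxy}tri(propan-2-yl)silane, via aryllithium 7 (not isolated)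
Conditions: n-BuLi, THF, 0 °C to rt; CuBr·SMe2 (20 mol%), then 6, −40 °C to rt
Reagents that add atoms: none
Why: Directed ortho-metalation occurs only at the carbon flanked by both OMOM groups, and copper-catalysed SN2 allylation with geranyl bromide installs the side chain with its (E) alkene unchanged.

**Step 6**
Reactants: 8 {4-[(2E)-3,7-dimethylocta-2,6-dien-1-yl]-3,5-bis(methoxymethoxy)phenoxy}tri(propan-2-yl)silane
Product: 9 4-[(2E)-3,7-dimethylocta-2,6-dien-1-yl]-3,5-bis(methoxymethoxy)phenol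
Conditions: TBAF, THF, 0 °C; aq. NH4Cl
Reagents that add atoms: none
Why: Fluoride desilylation frees the one oxygen that will become the ring C oxygen, without touching the MOM acetals or the alkenes.

**Step 7**
Reactants: 9 4-[(2E)-3,7-dimethylocta-2,6-dien-1-yl]-3,5-bis(methoxymethoxy)phenol
Product: 10 2-[(2E)-3,7-dimethylocta-2,6-dien-1-yl]-5-(1-ethoxyethoxy)-1,3-bis(methoxymethoxy)benzene
Conditions: ethyl vinyl ether, PPTS (5 mol%), CH2Cl2, rt
Reagents that add atoms: ethyl vinyl ether, C=COCC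
Why: Acid-catalysed addition of the phenol to the enol ether gives an ethoxyethyl acetal that directs lithiation, resists a retro-Brook shift (unlike a silyl ether) and is far more acid-labile than MOM.

**Step 8**
Reactants: 10 2-[(2E)-3,7-dimethylocta-2,6-dien-1-yl]-5-(1-ethoxyethoxy)-1,3-bis(methoxymethoxy)benzene
Product: 12 1-{3-[(2E)-3,7-dimethylocta-2,6-dien-1-yl]-6-(1-ethoxyethoxy)-2,4-bis(methoxymethoxy)phenyl}ethan-1-one, via aryllithium 11 (not isolated)
Conditions: n-BuLi, TMEDA, THF, −20 to 0 °C; MeC(O)N(OMe)Me, −78 to 0 °C; aq. NH4Cl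
Reagents that add atoms: N-methoxy-N-methylacetamide, CC(=O)N(C)OC
Why: Directed ortho-metalation at one of the two equivalent ring CH positions (each between two acetal oxygens) followed by Weinreb ketone synthesis gives the methyl ketone without over-addition.

**Step 9**
Reactants: 12 1-{3-[(2E)-3,7-dimethylocta-2,6-dien-1-yl]-6-(1-ethoxyethoxy)-2,4-bis(methoxymethoxy)phenyl}ethan-1-one
Product: 13 1-{3-[(2E)-3,7-dimethylocta-2,6-dien-1-yl]-6-hydroxy-2,4-bis(methoxymethoxy)phenyl}ethan-1-one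
Conditions: PPTS (20 mol%), EtOH, 40 °C
Reagents that add atoms: none
Why: Mild transacetalisation removes only the ethoxyethyl group, leaving a single free phenol on the side of the acetyl group away from the geranyl chain.

**Step 10**
Reactants: 14 syringaldehyde
Product: 15 3,5-dimethoxy-4-(methoxymethoxy)benzaldehyde
Conditions: NaH, MOMCl, DMF, 0 °C to rt
Reagents that add atoms: chloromethyl methyl ether (MOMCl), COCCl
Why: Williamson-type O-alkylation masks the phenol so that the aldehyde is not deactivated as a phenoxide in the aldol step.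

**Step 11**
Reactants: 13 1-{3-[(2E)-3,7-dimethylocta-2,6-dien-1-yl]-6-hydroxy-2,4-bis(methoxymethoxy)phenyl}ethan-1-one; 15 3,5-dimethoxy-4-(methoxymethoxy)benzaldehyde
Product: 17 (2E)-1-{3-[(2E)-3,7-dimethylocta-2,6-dien-1-yl]-6-hydroxy-2,4-bis(methoxymethoxy)phenyl}-3-[3,5-dimethoxy-4-(methoxymethoxy)phenyl]prop-2-en-1-one, via aldol adduct 16 (not isolated)
Conditions: KOH (50% aq.), EtOH, 0 °C to rt, 36 h; cold aq. NH4Cl to pH 7
Reagents that add atoms: none
Why: Claisen–Schmidt (crossed aldol) condensation: the enolate of 13 adds to the non-enolisable aldehyde 15, forming the future C2–C3 bond, and the aldol 16 dehydrates by E1cB to the (E)-chalcone.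

**Step 12**
Reactants: 17 (2E)-1-{3-[(2E)-3,7-dimethylocta-2,6-dien-1-yl]-6-hydroxy-2,4-bis(methoxymethoxy)phenyl}-3-[3,5-dimethoxy-4-(methoxymethoxy)phenyl]prop-2-en-1-one
Product: 18 rac-6-[(2E)-3,7-dimethylocta-2,6-dien-1-yl]-2-[3,5-dimethoxy-4-(methoxymethoxy)phenyl]-5,7-bis(methoxymethoxy)-2,3-dihydro-4H-chromen-4-one
Conditions: NaOAc, EtOH, reflux, 24–48 h (recovered 17 recycled)
Reagents that add atoms: none
Why: Intramolecular oxa-Michael addition of the only free phenol closes ring C with 6-geranyl regiochemistry and creates C2 as a racemate, the flanking OMOM group twisting the enone and favouring the closed form.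

**Step 13**
Reactants: 18 rac-6-[(2E)-3,7-dimethylocta-2,6-dien-1-yl]-2-[3,5-dimethoxy-4-(methoxymethoxy)phenyl]-5,7-bis(methoxymethoxy)-2,3-dihydro-4H-chromen-4-one
Product: 19 (2S)-6-[(2E)-3,7-dimethylocta-2,6-dien-1-yl]-2-[3,5-dimethoxy-4-(methoxymethoxy)phenyl]-5,7-bis(methoxymethoxy)-2,3-dihydro-4H-chromen-4-one
Conditions: Cp*RhCl[(R,R)-TsDPEN] (1 mol%), HCO2H/Et3N (5:2), EtOAc, 25 °C, stopped at 52–55% conversion; chromatography
Reagents that add atoms: none
Why: Kinetic resolution by Noyori-type asymmetric transfer hydrogenation: the (R,R)-catalyst forms (4R)-carbinols and is matched with the (2R)-ketone (2,4-cis product), so that enantiomer is reduced and the (2S)-ketone is recovered in high ee, while isolated alkenes and MOM ethers are inert.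

**Step 14**
Reactants: 19 (2S)-6-[(2E)-3,7-dimethylocta-2,6-dien-1-yl]-2-[3,5-dimethoxy-4-(methoxymethoxy)phenyl]-5,7-bis(methoxymethoxy)-2,3-dihydro-4H-chromen-4-one
Product: 20 (2S)-6-[(2E)-3,7-dimethylocta-2,6-dien-1-yl]-5,7-dihydroxy-2-(4-hydroxy-3,5-dimethoxyphenyl)-2,3-dihydro-4H-chromen-4-one
Conditions: 3 M aq. HCl/MeOH (1:5), 40 °C, monitored and stopped at full conversion
Reagents that add atoms: none
Why: Acid-catalysed acetal solvolysis removes the three MOM groups under conditions mild enough to spare the geranyl alkenes and, being base-free, to avoid ring-opening racemisation at C2.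

## Compound list

1 | resorcinol (benzene-1,3-diol) | Oc1cccc(O)c1 | starting material
2 | 1,3-bis(methoxymethoxy)benzene | COCOc1cccc(OCOC)c1 | intermediate
3 | 2-[3,5-bis(methoxymethoxy)phenyl]-4,4,5,5-tetramethyl-1,3,2-dioxaborolane | COCOc1cc(OCOC)cc(B2OC(C)(C)C(C)(C)O2)c1 | intermediate
4 | 3,5-bis(methoxymethoxy)phenol | COCOc1cc(O)cc(OCOC)c1 | intermediate
5 | [3,5-bis(methoxymethoxy)phenoxy]tri(propan-2-yl)silane | COCOc1cc(O[Si](C(C)C)(C(C)C)C(C)C)cc(OCOC)c1 | intermediate
6 | geranyl bromide, (2E)-1-bromo-3,7-dimethylocta-2,6-diene | BrC/C=C(\C)CCC=C(C)C | starting material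
7 | [2,6-bis(methoxymethoxy)-4-(triisopropylsilyloxy)phenyl]lithium (not isolated) | [Li]c1c(OCOC)cc(O[Si](C(C)C)(C(C)C)C(C)C)cc1OCOC | intermediate
8 | {4-[(2E)-3,7-dimethylocta-2,6-dien-1-yl]-3,5-bis(methoxymethoxy)phenoxy}tri(propan-2-yl)silane | COCOc1cc(O[Si](C(C)C)(C(C)C)C(C)C)cc(OCOC)c1C/C=C(\C)CCC=C(C)C | intermediate
9 | 4-[(2E)-3,7-dimethylocta-2,6-dien-1-yl]-3,5-bis(methoxymethoxy)phenol | COCOc1cc(O)cc(OCOC)c1C/C=C(\C)CCC=C(C)C | intermediate
10 | 2-[(2E)-3,7-dimethylocta-2,6-dien-1-yl]-5-(1-ethoxyethoxy)-1,3-bis(methoxymethoxy)benzene (racemic acetal) | CCOC(C)Oc1cc(OCOC)c(C/C=C(\C)CCC=C(C)C)c(OCOC)c1 | intermediate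
11 | {3-[(2E)-3,7-dimethylocta-2,6-dien-1-yl]-6-(1-ethoxyethoxy)-2,4-bis(methoxymethoxy)phenyl}lithium (not isolated) | [Li]c1c(OC(C)OCC)cc(OCOC)c(C/C=C(\C)CCC=C(C)C)c1OCOC | intermediate
12 | 1-{3-[(2E)-3,7-dimethylocta-2,6-dien-1-yl]-6-(1-ethoxyethoxy)-2,4-bis(methoxymethoxy)phenyl}ethan-1-one (racemic acetal) | CC(=O)c1c(OC(C)OCC)cc(OCOC)c(C/C=C(\C)CCC=C(C)C)c1OCOC | intermediate
13 | 1-{3-[(2E)-3,7-dimethylocta-2,6-dien-1-yl]-6-hydroxy-2,4-bis(methoxymethoxy)phenyl}ethan-1-one | CC(=O)c1c(O)cc(OCOC)c(C/C=C(\C)CCC=C(C)C)c1OCOC | intermediate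
14 | syringaldehyde (4-hydroxy-3,5-dimethoxybenzaldehyde) | COc1cc(C=O)cc(OC)c1O | starting material
15 | 3,5-dimethoxy-4-(methoxymethoxy)benzaldehyde | COCOc1c(OC)cc(C=O)cc1OC | intermediate
16 | rac-1-{3-[(2E)-3,7-dimethylocta-2,6-dien-1-yl]-6-hydroxy-2,4-bis(methoxymethoxy)phenyl}-3-hydroxy-3-[3,5-dimethoxy-4-(methoxymethoxy)phenyl]propan-1-one (not isolated) | COCOc1c(OC)cc(C(O)CC(=O)c2c(O)cc(OCOC)c(C/C=C(\C)CCC=C(C)C)c2OCOC)cc1OC | intermediate
17 | (2E)-1-{3-[(2E)-3,7-dimethylocta-2,6-dien-1-yl]-6-hydroxy-2,4-bis(methoxymethoxy)phenyl}-3-[3,5-dimethoxy-4-(methoxymethoxy)phenyl]prop-2-en-1-one | COCOc1c(OC)cc(/C=C/C(=O)c2c(O)cc(OCOC)c(C/C=C(\C)CCC=C(C)C)c2OCOC)cc1OC | intermediate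
18 | rac-6-[(2E)-3,7-dimethylocta-2,6-dien-1-yl]-2-[3,5-dimethoxy-4-(methoxymethoxy)phenyl]-5,7-bis(methoxymethoxy)-2,3-dihydro-4H-chromen-4-one | COCOc1c(OC)cc(C2CC(=O)c3c(cc(OCOC)c(C/C=C(\C)CCC=C(C)C)c3OCOC)O2)cc1OC | intermediate
19 | (2S)-6-[(2E)-3,7-dimethylocta-2,6-dien-1-yl]-2-[3,5-dimethoxy-4-(methoxymethoxy)phenyl]-5,7-bis(methoxymethoxy)-2,3-dihydro-4H-chromen-4-one | COCOc1c(OC)cc([C@@H]2CC(=O)c3c(cc(OCOC)c(C/C=C(\C)CCC=C(C)C)c3OCOC)O2)cc1OC | intermediate
20 | (2S)-6-[(2E)-3,7-dimethylocta-2,6-dien-1-yl]-5,7-dihydroxy-2-(4-hydroxy-3,5-dimethoxyphenyl)-2,3-dihydro-4H-chromen-4-one | COc1cc([C@@H]2CC(=O)c3c(cc(O)c(C/C=C(\C)CCC=C(C)C)c3O)O2)cc(OC)c1O | target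

## Step count and risk

Total steps: 14. Longest linear sequence: 13 (steps 1–9, then 11–14); step 10 is the one-step branch to aldehyde 15.

Steps most likely to fail:

**Step 8 (second metalation and acetylation).** Deprotonation at the benzylic-allylic CH2 of the geranyl group, or enolisation of the Weinreb amide by the hindered aryllithium, could cut the yield. The fallback avoids organolithium chemistry. It sets out from phenol 9 and comes back to the route at ketone 13, so steps 7–9 are not needed. Magnesium-mediated ortho-formylation (MgCl2, Et3N, paraformaldehyde, MeCN, reflux; the two ortho positions of 9 are equivalent) gives 3-[(2E)-3,7-dimethylocta-2,6-dien-1-yl]-6-hydroxy-2,4-bis(methoxymethoxy)benzaldehyde F1. Addition of MeMgBr (3 equiv, THF, −78 to 0 °C) gives 4-[(2E)-3,7-dimethylocta-2,6-dien-1-yl]-2-(1-hydroxyethyl)-3,5-bis(methoxymethoxy)phenol F2, which is used crude and oxidised with MnO2 (CH2Cl2, rt) to 13.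

**Step 13 (kinetic resolution).** The selectivity factor on this hindered 5-OMOM ketone may be too low to leave the (2S)-ketone in high ee at acceptable conversion. The fallback sets out from racemate 18 and comes back at 19, carrying the wanted enantiomer through as the carbinol. With the enantiomeric catalyst Cp*RhCl[(S,S)-TsDPEN] (HCO2H/Et3N, EtOAc), stopped near 45% conversion, the (2S)-ketone is the one reduced. The product (2S,4S)-6-[(2E)-3,7-dimethylocta-2,6-dien-1-yl]-2-[3,5-dimethoxy-4-(methoxymethoxy)phenyl]-5,7-bis(methoxymethoxy)-3,4-dihydro-2H-chromen-4-ol F3 is separated from unreacted ketone, enriched by recrystallisation if needed, and re-oxidised with Dess–Martin periodinane (NaHCO3, CH2Cl2, 0 °C) to 19.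

**Step 14 (acidic removal of three MOM groups beside a geranyl chain).** Protic acid can cyclise the geranyl group onto the neighbouring phenols or add methanol to the alkenes. The fallback sets out from 19 and comes back at 20 by buffered silyl transfer, with no Brønsted acid. TMSOTf and 2,2'-bipyridyl (MeCN, 0 °C to rt) convert the aryl MOM ethers into (2S)-6-[(2E)-3,7-dimethylocta-2,6-dien-1-yl]-2-[3,5-dimethoxy-4-(trimethylsilyloxy)phenyl]-5,7-bis(trimethylsilyloxy)-2,3-dihydro-4H-chromen-4-one F4, and addition of pH 7 aqueous buffer hydrolyses the silyl ethers to 20.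

## Further compounds

F1 | step 8 | 3-[(2E)-3,7-dimethylocta-2,6-dien-1-yl]-6-hydroxy-2,4-bis(methoxymethoxy)benzaldehyde | O=Cc1c(O)cc(OCOC)c(C/C=C(\C)CCC=C(C)C)c1OCOC
F2 | step 8 | 4-[(2E)-3,7-dimethylocta-2,6-dien-1-yl]-2-(1-hydroxyethyl)-3,5-bis(methoxymethoxy)phenol (racemic) | CC(O)c1c(O)cc(OCOC)c(C/C=C(\C)CCC=C(C)C)c1OCOC
F3 | step 13 | (2S,4S)-6-[(2E)-3,7-dimethylocta-2,6-dien-1-yl]-2-[3,5-dimethoxy-4-(methoxymethoxy)phenyl]-5,7-bis(methoxymethoxy)-3,4-dihydro-2H-chromen-4-ol | COCOc1c(OC)cc([C@@H]2C[C@H](O)c3c(cc(OCOC)c(C/C=C(\C)CCC=C(C)C)c3OCOC)O2)cc1OC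
F4 | step 14 | (2S)-6-[(2E)-3,7-dimethylocta-2,6-dien-1-yl]-2-[3,5-dimethoxy-4-(trimethylsilyloxy)phenyl]-5,7-bis(trimethylsilyloxy)-2,3-dihydro-4H-chromen-4-one | COc1cc([C@@H]2CC(=O)c3c(cc(O[Si](C)(C)C)c(C/C=C(\C)CCC=C(C)C)c3O[Si](C)(C)C)O2)cc(OC)c1O[Si](C)(C)C
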